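**Retrosynthetic overview**

1. Target: 21-(furan-2-yl)henicosa-14,16-diyn-1-ol (chain C1–C21; furan O1′, C2′–C5′ attached at C21). The key disconnection is C19–C20, the central bond of the saturated C18–C21 tether. Both carbons are plain primary CH2 groups, C19 homopropargylic to the C14–C17 diyne and C20 homofurfurylic to furan C2′. Each therefore maps onto the α-carbon of a simple carboxylic acid and can be released as an unconjugated primary radical by loss of CO2. The two N-hydroxyphthalimide esters are joined by a cathodic Ni-electrocatalytic doubly decarboxylative C(sp3)–C(sp3) coupling, chosen because the furan ring is labile to oxidation but inert to reduction.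
2. Diyne half: the C15–C16 sp–sp bond comes from a Cadiot–Chodkiewicz coupling of the 1-bromoalkyne of O-TBS pentadec-14-yn-1-ol with pent-4-ynoic acid.
3. Pentadec-14-yn-1-ol: C-alkylation of propargyl alcohol with 1-bromododecane, then alkyne zipper isomerisation to the chain end.
4. Furan half: commercial 3-(furan-2-yl)propanoic acid. No ring is formed anywhere in the route; the furan (O1′, C2′–C5′) is carried intact.
5. End game: fluoride desilylation of the primary TBS ether.

Key step: step 8

Remark: the target has no stereocentre, no stereogenic double bond and no other stereogenic element, so it is one achiral compound and no step has to set or preserve configuration. The 1,3-diyne intermediates 9, 10, 13 and 14 should be handled in solution and protected from light.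

**Route**

Step 1
Reactants: 1 prop-2-yn-1-ol (propargyl alcohol); 2 1-bromododecane
Product: 4 pentadec-2-yn-1-ol, via dilithiated prop-2-yn-1-ol 3 (not isolated)
Conditions: 1 (1.2 equiv), n-BuLi (2.4 equiv), THF–HMPA, −78 → 0 °C; then 2, 0 °C → rt; H2O quench
Reagents that add atoms: none
Why: Double deprotonation gives the O,C-dilithio species, whose acetylide carbon is far more nucleophilic than the alkoxide oxygen, so the primary bromide should be displaced at carbon (acetylide SN2 alkylation).

Step 2
Reactants: 4 pentadec-2-yn-1-ol
Product: 5 pentadec-14-yn-1-ol
Conditions: NaH (5 equiv), H2N(CH2)3NH2, 70 °C, then 4, 55 °C; H2O quench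
Reagents that add atoms: none
Why: Alkyne zipper reaction: the aminopropylamide base moves the triple bond along the unbranched chain by repeated propargyl/allenyl prototropy, and irreversible formation of the terminal acetylide should drain the equilibrium to the chain end remote from the alkoxide.

Step 3
Reactants: 5 pentadec-14-yn-1-ol
Product: 6 tert-butyl(dimethyl)(pentadec-14-yn-1-yloxy)silane
Conditions: TBSCl (1.2 equiv), imidazole (2.2 equiv), DMF, rt
Reagents that add atoms: tert-butyldimethylsilyl chloride, CC(C)(C)[Si](C)(C)Cl
Why: Standard imidazole-mediated silylation masks the only hydroxyl group so that it cannot be acylated by the active esters made later.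

Step 4
Reactants: 6 tert-butyl(dimethyl)(pentadec-14-yn-1-yloxy)silane
Product: 7 [(15-bromopentadec-14-yn-1-yl)oxy](tert-butyl)dimethylsilane
Conditions: NBS (1.1 equiv), AgNO3 (10 mol%), acetone, rt, dark
Reagents that add atoms: N-bromosuccinimide, BrN1C(=O)CCC1=O
Why: Silver(I)-catalysed electrophilic bromination of the terminal alkyne through the silver acetylide is selective for the sp C–H bond and should leave the silyl ether untouched.

Step 5
Reactants: 7 [(15-bromopentadec-14-yn-1-yl)oxy](tert-butyl)dimethylsilane; 8 pent-4-ynoic acid
Product: 9 20-[(tert-butyldimethylsilyl)oxy]icosa-4,6-diynoic acid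
Conditions: 8 (1.3 equiv), CuCl (10 mol%), NH2OH·HCl (30 mol%), n-BuNH2, H2O/MeOH/THF, 0 °C → rt, dark; then aq. citric acid to pH 4
Reagents that add atoms: none
Why: Cadiot–Chodkiewicz coupling: the copper(I) acetylide of 8 should couple with bromoalkyne 7 to give the unsymmetrical sp–sp bond, with hydroxylamine holding copper at Cu(I) to suppress Glaser homocoupling; the carboxylate and the TBS ether are inert.

Step 6
Reactants: 9 20-[(tert-butyldimethylsilyl)oxy]icosa-4,6-diynoic acid
Product: 10 1,3-dioxoisoindolin-2-yl 20-[(tert-butyldimethylsilyl)oxy]icosa-4,6-diynoate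
Conditions: N-hydroxyphthalimide (1.1 equiv), DIC (1.1 equiv), DMAP (10 mol%), CH2Cl2, 0 °C → rt, dark
Reagents that add atoms: N-hydroxyphthalimide, ON1C(=O)c2ccccc2C1=O
Why: Steglich-type carbodiimide esterification, in which the acidic N-hydroxy imide intercepts the O-acylisourea to give the redox-active ester without touching the diyne or silyl ether.

Step 7
Reactants: 11 3-(furan-2-yl)propanoic acid
Product: 12 1,3-dioxoisoindolin-2-yl 3-(furan-2-yl)propanoate
Conditions: N-hydroxyphthalimide (1.1 equiv), DIC (1.1 equiv), DMAP (10 mol%), CH2Cl2, 0 °C → rt
Reagents that add atoms: N-hydroxyphthalimide, ON1C(=O)c2ccccc2C1=O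
Why: The same Steglich-type carbodiimide esterification; the neutral, non-oxidising conditions are compatible with the acid- and oxidant-sensitive furan.

Step 8
Reactants: 10 1,3-dioxoisoindolin-2-yl 20-[(tert-butyldimethylsilyl)oxy]icosa-4,6-diynoate; 12 1,3-dioxoisoindolin-2-yl 3-(furan-2-yl)propanoate
Product: 13 tert-butyl{[21-(furan-2-yl)henicosa-14,16-diyn-1-yl]oxy}dimethylsilane
Conditions: 10 (1.0 equiv), 12 (3.0 equiv), NiCl2·6H2O (20 mol%), 2,2′:6′,2″-terpyridine (20 mol%), AgNO3 (0.3 equiv), NMP, Mg(+)/RVC(−), undivided cell, constant current, rt, dark; then cold 0.5 M HCl work-up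
Reagents that add atoms: none
Why: Cathodically generated low-valent (terpyridine)nickel transfers an electron to each N-acyloxyphthalimide, which fragments to phthalimide anion, CO2 and a primary alkyl radical (C19 from 10, C20 from 12); the two alkyl groups are collected on nickel and C(sp3)–C(sp3) reductive elimination forms the C19–C20 bond, while the sacrificial Mg anode supplies the electrons and its Mg2+ pairs with the phthalimide anion. The closest known reaction type is the Ni-electrocatalytic doubly decarboxylative coupling of two primary alkyl redox-active esters, a reductive counterpart of the mixed Kolbe electrolysis. No ring is closed and no stereocentre is created. The step needs cross-coupling over homocoupling, which is secured by using the inexpensive furan ester 12 in threefold excess over the diyne ester 10, so that the statistical by-product is mainly the small, non-polar furan homodimer. It also needs chemoselectivity for the two N–O esters over the diyne, the furan and the silyl ether: the active esters are the most easily reduced groups present, the furan is labile only to oxidation (which is why an anodic Kolbe process is avoided), and the tridentate ligand leaves no free cis site on nickel for β-hydride elimination or alkyne insertion. Neither radical is conjugated (C19 is homopropargylic, C20 homofurfurylic), so neither should isomerise to an allenyl or furfuryl position before it is captured.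

Step 9
Reactants: 13 tert-butyl{[21-(furan-2-yl)henicosa-14,16-diyn-1-yl]oxy}dimethylsilane
Product: 14 21-(furan-2-yl)henicosa-14,16-diyn-1-ol
Conditions: TBAF (1.2 equiv), THF, 0 °C → rt, dark; aqueous work-up
Reagents that add atoms: none
Why: Fluoride-driven desilylation, powered by the strong Si–F bond, should cleave the primary TBS ether under non-acidic conditions that spare the furan and the diyne.

**Compound list**

1 | prop-2-yn-1-ol (propargyl alcohol) | C#CCO | starting material
2 | 1-bromododecane | CCCCCCCCCCCCBr | starting material
3 | dilithiated prop-2-yn-1-ol (lithium alkoxide and lithium acetylide, not isolated) | [Li+].[Li+].[O-]CC#[C-] | intermediate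
4 | pentadec-2-yn-1-ol | CCCCCCCCCCCCC#CCO | intermediate
5 | pentadec-14-yn-1-ol | OCCCCCCCCCCCCCC#C | intermediate
6 | tert-butyl(dimethyl)(pentadec-14-yn-1-yloxy)silane | CC(C)(C)[Si](C)(C)OCCCCCCCCCCCCCC#C | intermediate
7 | [(15-bromopentadec-14-yn-1-yl)oxy](tert-butyl)dimethylsilane | CC(C)(C)[Si](C)(C)OCCCCCCCCCCCCCC#CBr | intermediate
8 | pent-4-ynoic acid | C#CCCC(=O)O | starting material
9 | 20-[(tert-butyldimethylsilyl)oxy]icosa-4,6-diynoic acid | CC(C)(C)[Si](C)(C)OCCCCCCCCCCCCCC#CC#CCCC(=O)O | intermediate
10 | 1,3-dioxoisoindolin-2-yl 20-[(tert-butyldimethylsilyl)oxy]icosa-4,6-diynoate | CC(C)(C)[Si](C)(C)OCCCCCCCCCCCCCC#CC#CCCC(=O)ON1C(=O)c2ccccc2C1=O | intermediate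
11 | 3-(furan-2-yl)propanoic acid | OC(=O)CCc1ccco1 | starting material
12 | 1,3-dioxoisoindolin-2-yl 3-(furan-2-yl)propanoate | O=C(CCc1ccco1)ON1C(=O)c2ccccc2C1=O | intermediate
13 | tert-butyl{[21-(furan-2-yl)henicosa-14,16-diyn-1-yl]oxy}dimethylsilane | CC(C)(C)[Si](C)(C)OCCCCCCCCCCCCCC#CC#CCCCCc1ccco1 | intermediate
14 | 21-(furan-2-yl)henicosa-14,16-diyn-1-ol | OCCCCCCCCCCCCCC#CC#CCCCCc1ccco1 | target

**Step count**

Total steps: 9. Longest linear sequence: 8 (steps 1–6, 8, 9); step 7 is a one-step branch.

**Steps most likely to fail, with fallbacks**

Step 8. The two primary radicals are generated at similar rates, so statistical homodimerisation may consume the diyne ester. Low-valent nickel may also engage the conjugated diyne instead of turning over. The fallback gives up the C19–C20 union and makes the C15–C16 sp–sp bond last; it sets out from bromoalkyne 7 and comes back to the route at 13. Furan is lithiated at C2 (n-BuLi, THF, 0 °C) and alkylated with 1-bromo-4-chlorobutane to give 2-(4-chlorobutyl)furan F1. Displacement of the chloride with lithium acetylide–ethylenediamine complex in DMSO should give 2-(hex-5-yn-1-yl)furan F2. Cadiot–Chodkiewicz coupling of F2 with 7 (CuCl, NH2OH·HCl, n-BuNH2, MeOH/THF) should then deliver 13, which is desilylated as in step 9.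

Step 5. Halogen–copper exchange between the copper acetylide and the bromoalkyne may lead to symmetrical homocoupling. This is made worse by phase separation between the lipophilic bromoalkyne and the aqueous carboxylate. The fallback replaces the haloalkyne coupling by an oxidative coupling of two terminal alkynes in a homogeneous organic phase; it sets out from terminal alkyne 6 (omitting step 4) and comes back at 9. Acid 8 is esterified (MeOH, cat. H2SO4) to methyl pent-4-ynoate F3. Alkyne 6 is cross-coupled with a fivefold excess of F3 under Glaser–Hay-type aerobic Ni/Cu co-catalysis (NiCl2·6H2O, CuI, TMEDA, air, THF, rt) to give methyl 20-[(tert-butyldimethylsilyl)oxy]icosa-4,6-diynoate F4; the polar diester homodimer is removed by chromatography. Saponification (LiOH, THF/H2O, 0 °C) then liberates 9.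

Step 1. The poorly soluble dilithio species may react sluggishly, so that O-alkylation and E2 elimination of the bromide compete and conversion stays low. The fallback replaces the dianion by a protected monoanion; it sets out from 1 and comes back at 4. Alcohol 1 is protected with 3,4-dihydro-2H-pyran (PPTS, CH2Cl2) as 2-(prop-2-yn-1-yloxy)oxane F5. Its lithium acetylide (n-BuLi, THF/DMPU, −78 °C → rt) is alkylated with 2 to give 2-(pentadec-2-yn-1-yloxy)oxane F6. Acetal exchange (TsOH, MeOH, rt) then releases 4.

**Further compounds**

F1 | step 8 | 2-(4-chlorobutyl)furan | ClCCCCc1ccco1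
F2 | step 8 | 2-(hex-5-yn-1-yl)furan | C#CCCCCc1ccco1
F3 | step 5 | methyl pent-4-ynoate | C#CCCC(=O)OC
F4 | step 5 | methyl 20-[(tert-butyldimethylsilyl)oxy]icosa-4,6-diynoate | CC(C)(C)[Si](C)(C)OCCCCCCCCCCCCCC#CC#CCCC(=O)OC
F5 | step 1 | 2-(prop-2-yn-1-yloxy)oxane | C#CCOC1CCCCO1
F6 | step 1 | 2-(pentadec-2-yn-1-yloxy)oxane | CCCCCCCCCCCCC#CCOC1CCCCO1
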